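The numbers are invented; the flask was simulated.

Each substrate that reacts leaves, through the intermediate, as one target or one decomposed reagent, and each target costs one second reagent.

substrate 0.50 M (in portions, 3); coupling partner 0.900 M; second reagent 0.475 M; time 15 d; the portions of substrate follow each other after 25 min, the first at the start

    substrate + coupling partner → intermediate (k1 = 0.0180 /M/min)
    second reagent + intermediate → target (k2 = 0.0150 /M/min)
    intermediate → decomposed reagent (k3 = 0.0223 /min)

* at 15 d, what has stopped the reaction, if anything has (all of the substrate has reacted / it is still moving / the second reagent has run out first / the coupling partner has run out first)
* the target standing at 15 d, as a percentage of the substrate charged

- the reaction counts as stopped when no species that holds the substrate changes by six tenths of a point or more over the second half of the time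
- run time (flask): 15 d

The coupling partner's charge exceeds the substrate's. Even the 0.400 M of it that outlasts the substrate gives the substrate a half-life of 96.3 min, far shorter than 15 d. So this reckoning expects the substrate to be used up, and the target is then the substrate charged times the mean share that capture wins.

That share comes from the capture ratio (a selectivity factor): the capture constant times [second reagent], divided by the decomposition constant. Both rates carry [intermediate] to the same power, so it cancels, and neither [substrate] nor [coupling partner] enters. At the start the ratio is 0.320, so decomposition leads. Capture per intermediate slows as [second reagent] falls, and the ratio falls with the fraction of it left. Decomposition per intermediate keeps its constant.

share at the start = ratio/(one + ratio) = 24.2%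

first pass: fraction left 0.745, end share 19.2%, mean 21.7%

second pass: fraction left 0.771, end share 19.8%, mean 22.0%

The forecast says that all of the substrate has reacted and gives 21.9% of target: “only about a fifth of the substrate ends up as target”.

For this flask the simulation reports that all of the substrate has reacted, with 21.9% of target and 76.9% of the second reagent left, and the gradual adding leaves the target unchanged. In the neighbouring flask with 1.9 M of second reagent, the ratio starts at 1.28, which gives a share of 56.1%. The fraction of its second reagent left is then reckoned at 0.852, the end share at 52.1% and the mean at 54.1%. That neighbouring flask gives 54.2% of target, with 86% of its second reagent left.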